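**Plan**

Ring atoms are numbered as in 7-oxabicyclo[4.1.0]heptan-2-one (C1 oxirane C–Me, C2 C=O, C3 CH–O-angelate, C4 CH–side chain, C6 oxirane CH); the side chain is C1′ (=CH2), C2′, C3′ (CH–O-senecioate).

1. Cuts, in retrosynthetic order: C2′–C3′ (alkene carbon on ring C4 to the ester-bearing carbinol carbon), giving alkenyl triflate 14 and racemic 1-chloroalkyl senecioate 18; then C3–O (angelate, by SN2); then the enol triflate C–O back to an acetyl group, which is the ozonised isopropenyl group of (S)-carvone; then C3–OH and the oxirane back to the carvone enone.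
2. Enabling feature: C3′ is a secondary carbon whose oxygen is already an ester, and its partner C2′ is the internal carbon of a 1,1-disubstituted alkene on ring C4. C3′ is therefore available as an α-acyloxyalkyl radical (from aldehyde + acyl chloride) and C2′ as the enol triflate of a methyl ketone. Two electrophilic carbons are joined reductively, so the bond, the senecioate and the C3′ stereocentre arrive together.
3. Forward order: the six-membered ring comes from (S)-carvone; oxirane (step 1); C3 oxygen (step 2); one-carbon excision and enol triflate (steps 4, 5); angelate (step 7); side chain joined last (step 10).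
4. Stereochemistry: C4 from (S)-carvone; C1/C6 by epoxidation anti to the C4 group; C3 by anti hydroxylation followed by inversion with cesium angelate (3,4-cis); C3′ by the chiral nickel catalyst.

Key step: step 10

Assumption: the sense of induction of the chiral ligand in step 10 cannot be predicted for this substrate, so both antipodes are to be tried and the one that gives (3′S) kept; 18 is used as the racemate because its stereocentre is erased at the radical stage.

**Route**

Step 1
Reactants: 1 (S)-(+)-carvone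
Product: 2 (1S,4S,6S)-1-methyl-4-(prop-1-en-2-yl)-7-oxabicyclo[4.1.0]heptan-2-one
Conditions: 30% aq. H2O2, NaOH (cat.), MeOH, 0 °C
Reagents that add atoms: hydrogen peroxide, OO
Why: Weitz–Scheffer nucleophilic epoxidation touches only the electron-poor enone C=C, and hydroperoxide should add anti to the isopropenyl group, so the oxirane (C1, C6) is set trans to the C4 substituent.

Step 2
Reactants: 2 (1S,4S,6S)-1-methyl-4-(prop-1-en-2-yl)-7-oxabicyclo[4.1.0]heptan-2-one
Product: 4 (1S,3R,4R,6S)-3-hydroxy-1-methyl-4-(prop-1-en-2-yl)-7-oxabicyclo[4.1.0]heptan-2-one, via potassium enolate 3 (not isolated)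
Conditions: KHMDS, THF, −78 °C; Davis oxaziridine, −78 °C; AcOH quench
Reagents that add atoms: 2-(phenylsulfonyl)-3-phenyloxaziridine, O=S(=O)(c1ccccc1)N1OC1c1ccccc1
Why: Only C3 carries α-hydrogens (C1 is quaternary), and in this enolate hydroxylation (Davis oxidation) the oxygen should be delivered to the face anti to the vicinal C4 isopropenyl group, setting C3 with OH trans to it.

Step 3
Reactants: 4 (1S,3R,4R,6S)-3-hydroxy-1-methyl-4-(prop-1-en-2-yl)-7-oxabicyclo[4.1.0]heptan-2-one
Product: 5 (1S,3R,4R,6S)-1-methyl-4-(prop-1-en-2-yl)-3-(triethylsilyloxy)-7-oxabicyclo[4.1.0]heptan-2-one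
Conditions: TESCl, imidazole, DMF, 0 °C → rt
Reagents that add atoms: chlorotriethylsilane, CC[Si](Cl)(CC)CC
Why: Standard silylation of a secondary alcohol turns the C3 oxygen into a base-stable group that is a poor leaving group, which is needed once an acetyl group sits on C4 (steps 4 and 5).

Step 4
Reactants: 5 (1S,3R,4R,6S)-1-methyl-4-(prop-1-en-2-yl)-3-(triethylsilyloxy)-7-oxabicyclo[4.1.0]heptan-2-one
Product: 7 (1S,3R,4S,6S)-4-acetyl-1-methyl-3-(triethylsilyloxy)-7-oxabicyclo[4.1.0]heptan-2-one, via secondary ozonide 6 (not isolated)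
Conditions: O3, CH2Cl2, −78 °C; PPh3, −78 °C → rt
Reagents that add atoms: ozone, [O-][O+]=O
Why: Ozonolysis with reductive work-up cleaves the only C=C to the methyl ketone under neutral conditions, so the now enolisable C4 centre (already in the favoured 3,4-trans arrangement) should keep its configuration.

Step 5
Reactants: 7 (1S,3R,4S,6S)-4-acetyl-1-methyl-3-(triethylsilyloxy)-7-oxabicyclo[4.1.0]heptan-2-one
Product: 9 (1S,3R,4S,6S)-1-methyl-3-(triethylsilyloxy)-4-[1-(trifluoromethanesulfonyloxy)ethenyl]-7-oxabicyclo[4.1.0]heptan-2-one, via terminal potassium enolate 8 (not isolated)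
Conditions: Comins' reagent, THF, −78 °C; KHMDS added last (internal quench); AcOH quench
Reagents that add atoms: N-(5-chloropyridin-2-yl)-1,1,1-trifluoro-N-(trifluoromethanesulfonyl)methanesulfonamide (Comins' reagent), O=S(=O)(N(c1ccc(Cl)cn1)S(=O)(=O)C(F)(F)F)C(F)(F)F
Why: In this kinetic enol triflate formation the bulky amide base should remove a proton from the unhindered acetyl CH3 and not from the tertiary C4–H or the tertiary silyloxy-bearing C3–H of the ring ketone, and the terminal enolate is trapped on oxygen as it forms.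

Step 6
Reactants: 9 (1S,3R,4S,6S)-1-methyl-3-(triethylsilyloxy)-4-[1-(trifluoromethanesulfonyloxy)ethenyl]-7-oxabicyclo[4.1.0]heptan-2-one
Product: 10 (1S,3R,4S,6S)-3-hydroxy-1-methyl-4-[1-(trifluoromethanesulfonyloxy)ethenyl]-7-oxabicyclo[4.1.0]heptan-2-one
Conditions: HF·pyridine, pyridine, THF, 0 °C
Reagents that add atoms: none
Why: Buffered fluoride cleavage of the TES ether is free of base, so the α-ketol (C3), the oxirane and the alkenyl triflate should survive.

Step 7
Reactants: 10 (1S,3R,4S,6S)-3-hydroxy-1-methyl-4-[1-(trifluoromethanesulfonyloxy)ethenyl]-7-oxabicyclo[4.1.0]heptan-2-one; 11 angelic acid, (2Z)-2-methylbut-2-enoic acid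
Product: 14 (1S,3S,4S,6S)-1-methyl-3-[(2Z)-2-methylbut-2-enoyloxy]-4-[1-(trifluoromethanesulfonyloxy)ethenyl]-7-oxabicyclo[4.1.0]heptan-2-one, via C3 triflate 12 (not isolated), via cesium angelate 13 (not isolated)
Conditions: Tf2O, 2,6-lutidine, CH2Cl2, −78 → −40 °C; then 13 [from 11, Cs2CO3, DMF, 4 Å MS, separate flask], 18-crown-6, −40 → 0 °C
Reagents that add atoms: none
Why: Carboxylate displacement of a secondary α-keto triflate is an SN2 reaction with inversion (E2 is disfavoured because C4–H is syn to the leaving group), so C3 becomes cis to the C4 substituent, and because the acid acts as nucleophile and is never activated the Z geometry of the angelate should be kept.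

Step 8
Reactants: 15 4-methylpent-3-en-1-ol
Product: 16 4-methylpent-3-enal
Conditions: Dess–Martin periodinane, NaHCO3, CH2Cl2, 0 °C → rt; used at once
Reagents that add atoms: none
Why: Dess–Martin oxidation under buffered, non-basic conditions should give the β,γ-unsaturated aldehyde without moving the double bond into conjugation.

Step 9
Reactants: 16 4-methylpent-3-enal; 17 3-methylbut-2-enoyl chloride (senecioyl chloride)
Product: 18 rac-1-chloro-4-methylpent-3-en-1-yl 3-methylbut-2-enoate
Conditions: ZnCl2 (cat.), CH2Cl2, −20 → 0 °C; used crude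
Reagents that add atoms: none
Why: Lewis-acid-catalysed addition of an acyl chloride across the aldehyde C=O gives the 1-chloroalkyl ester; the new centre is racemic and is erased in step 10.

Step 10
Reactants: 14 (1S,3S,4S,6S)-1-methyl-3-[(2Z)-2-methylbut-2-enoyloxy]-4-[1-(trifluoromethanesulfonyloxy)ethenyl]-7-oxabicyclo[4.1.0]heptan-2-one; 18 rac-1-chloro-4-methylpent-3-en-1-yl 3-methylbut-2-enoate
Product: 19 (1S,3S,4R,6S)-1-methyl-3-[(2Z)-2-methylbut-2-enoyloxy]-4-[(3S)-6-methyl-3-(3-methylbut-2-enoyloxy)hepta-1,5-dien-2-yl]-7-oxabicyclo[4.1.0]heptan-2-one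
Conditions: NiBr2·glyme (10 mol %), chiral bis(oxazoline) ligand (12 mol %, antipode chosen by trial), Mn powder (3 equiv), 18 (2 equiv), DMA/THF, 0 °C
Reagents that add atoms: none
Why: Proposed new method: low-valent Ni/bis(oxazoline) should add oxidatively to the alkenyl C–OTf bond of 14, the nickel manifold then abstracts chlorine from racemic 18 to give a planar α-acyloxyalkyl radical stabilised by the ester oxygen, this radical is captured at nickel, and reductive elimination from the alkenyl–Ni(III)–alkyl species forms C2′–C3′ while Mn returns nickel to the low-valent state. The closest known reaction types are the Ni-catalysed enantioconvergent couplings of racemic α-haloalkyl esters (made from aldehyde and acyl halide) with alkyl partners and the Ni/bis(oxazoline) asymmetric reductive cross-couplings of alkenyl halides with racemic secondary alkyl chlorides; combining the α-acyloxyalkyl electrophile with an α-branched alkenyl triflate is the untested element. No ring is closed. The one new stereocentre, C3′ (S), is set by the chiral ligand in the radical-capture and reductive-elimination sequence, the radical having lost the configuration of 18, and the ligand antipode matched with the bias of the neighbouring ring centre C4 is kept. The step needs cross- over homo-coupling, which the different activation modes of the C(sp2)–OTf bond (two-electron oxidative addition) and the C(sp3)–Cl bond (halogen abstraction) should secure, and it needs the epoxy ketone, the base-sensitive 3,4-cis α-acyloxy ketone and the product allylic ester to stay untouched, which the absence of base, the much faster reaction of triflate and chloride at 0 °C and a stop at full conversion of 14 should secure.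

**Compound list**

1 | (S)-(+)-carvone, (5S)-2-methyl-5-(prop-1-en-2-yl)cyclohex-2-en-1-one | C=C(C)[C@H]1CC=C(C)C(=O)C1 | starting material
2 | (1S,4S,6S)-1-methyl-4-(prop-1-en-2-yl)-7-oxabicyclo[4.1.0]heptan-2-one (oxirane trans to isopropenyl) | C=C(C)[C@H]1C[C@@H]2O[C@]2(C)C(=O)C1 | intermediate
3 | potassium enolate of 2 (C2–O−, C2=C3) | C=C(C)[C@H]1C[C@@H]2O[C@]2(C)C([O-])=C1.[K+] | intermediate
4 | (1S,3R,4R,6S)-3-hydroxy-1-methyl-4-(prop-1-en-2-yl)-7-oxabicyclo[4.1.0]heptan-2-one (OH trans to isopropenyl) | C=C(C)[C@H]1C[C@@H]2O[C@]2(C)C(=O)[C@@H]1O | intermediate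
5 | (1S,3R,4R,6S)-1-methyl-4-(prop-1-en-2-yl)-3-(triethylsilyloxy)-7-oxabicyclo[4.1.0]heptan-2-one | C=C(C)[C@H]1C[C@@H]2O[C@]2(C)C(=O)[C@@H]1O[Si](CC)(CC)CC | intermediate
6 | secondary ozonide (3-methyl-1,2,4-trioxolan-3-yl on C4) of 5, epimers at the ozonide carbon | CC3(OCOO3)[C@H]1C[C@@H]2O[C@]2(C)C(=O)[C@@H]1O[Si](CC)(CC)CC | intermediate
7 | (1S,3R,4S,6S)-4-acetyl-1-methyl-3-(triethylsilyloxy)-7-oxabicyclo[4.1.0]heptan-2-one | CC(=O)[C@H]1C[C@@H]2O[C@]2(C)C(=O)[C@@H]1O[Si](CC)(CC)CC | intermediate
8 | terminal potassium enolate of the acetyl group of 7 | C=C([O-])[C@H]1C[C@@H]2O[C@]2(C)C(=O)[C@@H]1O[Si](CC)(CC)CC.[K+] | intermediate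
9 | (1S,3R,4S,6S)-1-methyl-3-(triethylsilyloxy)-4-[1-(trifluoromethanesulfonyloxy)ethenyl]-7-oxabicyclo[4.1.0]heptan-2-one | C=C(OS(=O)(=O)C(F)(F)F)[C@H]1C[C@@H]2O[C@]2(C)C(=O)[C@@H]1O[Si](CC)(CC)CC | intermediate
10 | (1S,3R,4S,6S)-3-hydroxy-1-methyl-4-[1-(trifluoromethanesulfonyloxy)ethenyl]-7-oxabicyclo[4.1.0]heptan-2-one | C=C(OS(=O)(=O)C(F)(F)F)[C@H]1C[C@@H]2O[C@]2(C)C(=O)[C@@H]1O | intermediate
11 | angelic acid, (2Z)-2-methylbut-2-enoic acid | C/C=C(/C)C(=O)O | starting material
12 | (1S,3R,4S,6S)-1-methyl-3-(trifluoromethanesulfonyloxy)-4-[1-(trifluoromethanesulfonyloxy)ethenyl]-7-oxabicyclo[4.1.0]heptan-2-one | C=C(OS(=O)(=O)C(F)(F)F)[C@H]1C[C@@H]2O[C@]2(C)C(=O)[C@@H]1OS(=O)(=O)C(F)(F)F | intermediate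
13 | cesium (2Z)-2-methylbut-2-enoate (cesium angelate) | C/C=C(/C)C(=O)[O-].[Cs+] | intermediate
14 | (1S,3S,4S,6S)-1-methyl-3-[(2Z)-2-methylbut-2-enoyloxy]-4-[1-(trifluoromethanesulfonyloxy)ethenyl]-7-oxabicyclo[4.1.0]heptan-2-one (angelate cis to the C4 group) | C=C(OS(=O)(=O)C(F)(F)F)[C@H]1C[C@@H]2O[C@]2(C)C(=O)[C@H]1OC(=O)/C(C)=C\C | intermediate
15 | 4-methylpent-3-en-1-ol | CC(C)=CCCO | starting material
16 | 4-methylpent-3-enal | CC(C)=CCC=O | intermediate
17 | 3-methylbut-2-enoyl chloride (senecioyl chloride) | CC(C)=CC(=O)Cl | starting material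
18 | rac-1-chloro-4-methylpent-3-en-1-yl 3-methylbut-2-enoate | CC(C)=CCC(Cl)OC(=O)C=C(C)C | intermediate
19 | (1S,3S,4R,6S)-1-methyl-3-[(2Z)-2-methylbut-2-enoyloxy]-4-[(3S)-6-methyl-3-(3-methylbut-2-enoyloxy)hepta-1,5-dien-2-yl]-7-oxabicyclo[4.1.0]heptan-2-one | C=C([C@H](CC=C(C)C)OC(=O)C=C(C)C)[C@H]1C[C@@H]2O[C@]2(C)C(=O)[C@H]1OC(=O)/C(C)=C\C | target

**Summary**

Total steps: 10. Longest linear sequence: 8 (steps 1–7, then step 10).

**Steps most likely to fail**

Step 10 (proposed new method). What may go wrong: low-valent nickel or Mn(II) salts attack the epoxy ketone or the α-acyloxy ketone; the product allylic ester ionises at nickel; homocoupling dominates; or catalyst control at C3′ is poor against the bias of C4. Fallback, known chemistry: from 14 and aldehyde 16, a Cr/Ni-mediated Nozaki–Hiyama–Kishi coupling under the catalytic asymmetric protocol (CrCl2 cat., chiral oxazoline–sulfonamide ligand, NiCl2 cat., Mn, Cp2ZrCl2, LiCl, MeCN, rt) should form the same C2′–C3′ bond and give (1S,3S,4R,6S)-4-[(3S)-3-hydroxy-6-methylhepta-1,5-dien-2-yl]-1-methyl-3-[(2Z)-2-methylbut-2-enoyloxy]-7-oxabicyclo[4.1.0]heptan-2-one F1. Acylation of F1 with 17 (pyridine, cat. DMAP, CH2Cl2, 0 °C) returns to the route at 19. This fallback also makes chloro ester 18 unnecessary.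

Step 7. What may go wrong: the SN2 is slow because the bulky, weakly nucleophilic carboxylate must enter on the ring face that carries the C4 substituent, so elimination, enolisation (loss of C3 configuration) or decomposition of the α-keto triflate takes over. Fallback: from 10, triflate 12 is formed as before and displaced by the small, weakly basic nitrite ion (Bu4N+ NO2−, toluene/DMF, −20 °C) to give the inverted nitrite ester F2. F2 is hydrolysed on aqueous work-up to the 3,4-cis α-hydroxy ketone (1S,3S,4S,6S)-3-hydroxy-1-methyl-4-[1-(trifluoromethanesulfonyloxy)ethenyl]-7-oxabicyclo[4.1.0]heptan-2-one F3. F3 is then acylated with angelic 2,4,6-trichlorobenzoic anhydride F4 (from 11, 2,4,6-trichlorobenzoyl chloride, Et3N, toluene; then F3, no nucleophilic catalyst, 60 °C, to limit Z-to-E isomerisation), returning to the route at 14.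

Step 5. What may go wrong: regiocontrol of enolisation is lost (deprotonation at C3–H of the ring ketone or at C4–H, with epimerisation or β-elimination of the silyloxy group), or the terminal enolate closes onto the ring carbonyl by aldol addition. Fallback without an enolate: from 7, the less hindered acetyl carbonyl is condensed with 1,2-bis(tert-butyldimethylsilyl)hydrazine (cat. Sc(OTf)3) to the N-silyl hydrazone F5. F5 with I2 and tetramethylguanidine (Barton iodination) should give the alkenyl iodide (1S,3R,4S,6S)-4-(1-iodoethenyl)-1-methyl-3-(triethylsilyloxy)-7-oxabicyclo[4.1.0]heptan-2-one F6. F6 is taken through the conditions of steps 6 and 7: the hydroxy ketone F7, its C3 triflate F8 (not isolated), and with cesium angelate 13 the cis-angelate alkenyl iodide F9. F9 replaces 14 in step 10 and the route is rejoined at 19.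

**Further compounds**

F1 | step 10 | (1S,3S,4R,6S)-4-[(3S)-3-hydroxy-6-methylhepta-1,5-dien-2-yl]-1-methyl-3-[(2Z)-2-methylbut-2-enoyloxy]-7-oxabicyclo[4.1.0]heptan-2-one | C=C([C@H](CC=C(C)C)O)[C@H]1C[C@@H]2O[C@]2(C)C(=O)[C@H]1OC(=O)/C(C)=C\C
F2 | step 7 | (1S,3S,4S,6S)-1-methyl-3-(nitrosooxy)-4-[1-(trifluoromethanesulfonyloxy)ethenyl]-7-oxabicyclo[4.1.0]heptan-2-one (nitrite ester) | C=C(OS(=O)(=O)C(F)(F)F)[C@H]1C[C@@H]2O[C@]2(C)C(=O)[C@H]1ON=O
F3 | step 7 | (1S,3S,4S,6S)-3-hydroxy-1-methyl-4-[1-(trifluoromethanesulfonyloxy)ethenyl]-7-oxabicyclo[4.1.0]heptan-2-one | C=C(OS(=O)(=O)C(F)(F)F)[C@H]1C[C@@H]2O[C@]2(C)C(=O)[C@H]1O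
F4 | step 7 | (2Z)-2-methylbut-2-enoic 2,4,6-trichlorobenzoic anhydride | C/C=C(/C)C(=O)OC(=O)c1c(Cl)cc(Cl)cc1Cl
F5 | step 5 | N-(tert-butyldimethylsilyl)hydrazone of the acetyl group of 7 | CC(=NN[Si](C)(C)C(C)(C)C)[C@H]1C[C@@H]2O[C@]2(C)C(=O)[C@@H]1O[Si](CC)(CC)CC
F6 | step 5 | (1S,3R,4S,6S)-4-(1-iodoethenyl)-1-methyl-3-(triethylsilyloxy)-7-oxabicyclo[4.1.0]heptan-2-one | C=C(I)[C@H]1C[C@@H]2O[C@]2(C)C(=O)[C@@H]1O[Si](CC)(CC)CC
F7 | step 5 | (1S,3R,4S,6S)-3-hydroxy-4-(1-iodoethenyl)-1-methyl-7-oxabicyclo[4.1.0]heptan-2-one | C=C(I)[C@H]1C[C@@H]2O[C@]2(C)C(=O)[C@@H]1O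
F8 | step 5 | (1S,3R,4S,6S)-4-(1-iodoethenyl)-1-methyl-3-(trifluoromethanesulfonyloxy)-7-oxabicyclo[4.1.0]heptan-2-one | C=C(I)[C@H]1C[C@@H]2O[C@]2(C)C(=O)[C@@H]1OS(=O)(=O)C(F)(F)F
F9 | step 5 | (1S,3S,4S,6S)-4-(1-iodoethenyl)-1-methyl-3-[(2Z)-2-methylbut-2-enoyloxy]-7-oxabicyclo[4.1.0]heptan-2-one | C=C(I)[C@H]1C[C@@H]2O[C@]2(C)C(=O)[C@H]1OC(=O)/C(C)=C\C
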